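**Plan**
1. Numbering: C1 = ArCH2; C2–C7 = cyclohexane (C3 =CH2, C6–Br, C7 quaternary CH3); C8–C13 = chain (C10–Br, C11 CH3/OH); C14 = lactone carbinol carbon carrying the isopropenyl group (C15).
2. Feature used: C14 is both the O-bearing carbon of the 15-membered lactone and allylic to C15=CH2, so it can be the γ-carbon of a 3-aroyloxy-2-methylallyl chloride that already holds the ring oxygen. C13 is a plain CH2 that can arrive as a primary alkyl-metal made from a vinyl group on C11.
3. Retrosynthesis: C10–Br/C11–OH back to the C10=C11 alkene through its epoxide; the macrolide is cut at C13–C14; then C2–C7 together with C6–Br (bromonium cyclisation of an acyclic allylsilane); then C1–C2 and C3–CH2Si (carbocupration/benzylation) and C4–C5 (epoxy triflate alkylation).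
4. Forward: geraniol → epoxy dienyne; union with the benzylic bromide; cyclohexane ring; enol ester; 15-membered ring by C13–C14 closure; epoxide; bromohydrin; free phenol.
5. Stereochemistry: C6/C7 from a Sharpless epoxidation relayed through a bromonium ion; C2 from the chair transition state; C14 from a chiral copper catalyst; C10/C11 from a Shi epoxidation followed by SN2 opening with bromide.

Key step: step 17

Remark on the chemistry: the sense of induction of the copper catalyst (step 17) and of the fructose-derived ketone (step 18) is assigned from the accepted models; should it prove opposite, the other enantiomer of the ligand or ketone is used.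

Step 1
Reactants: 1 methyl 4-hydroxy-3-methylbenzoate
Product: 2 methyl 3-methyl-4-(triisopropylsilyloxy)benzoate
Conditions: iPr3SiCl, imidazole, DMF, rt
Reagents that add atoms: chlorotriisopropylsilane, CC(C)[Si](Cl)(C(C)C)C(C)C
Why: Silyl ether protection of the phenol; the hindered aryl silyl ether should survive the organocopper, Lewis-acid and mildly basic steps and leave with fluoride at the end.

Step 2
Reactants: 2 methyl 3-methyl-4-(triisopropylsilyloxy)benzoate
Product: 3 methyl 3-(bromomethyl)-4-(triisopropylsilyloxy)benzoate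
Conditions: NBS, AIBN (cat.), PhCF3, 80 °C
Reagents that add atoms: N-bromosuccinimide, O=C1CCC(=O)N1Br
Why: Wohl–Ziegler benzylic bromination; the aryl methyl group carries the only benzylic C–H bonds and the ester deactivates the ring towards electrophilic bromination.

Step 3
Reactants: 4 geraniol
Product: 5 (2R,3R)-2,3-epoxygeraniol
Conditions: Ti(OiPr)4 (5 mol %), D-(−)-diethyl tartrate (6 mol %), tBuOOH, 4 Å MS, CH2Cl2, −20 °C
Reagents that add atoms: tert-butyl hydroperoxide, CC(C)(C)OO
Why: Sharpless asymmetric epoxidation epoxidises only the allylic-alcohol alkene, and D-(−)-tartrate should direct oxygen to the face that gives the (2R,3R)-epoxide, whose carbons become C6 and C7.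

Step 4
Reactants: 5 (2R,3R)-2,3-epoxygeraniol; 6 1-(trimethylsilyl)propyne
Product: 8 (2R,3R)-2-methyl-2-(4-methylpent-3-en-1-yl)-3-[4-(trimethylsilyl)but-3-yn-1-yl]oxirane, via epoxy triflate 7 (not isolated)
Conditions: Tf2O, 2,6-lutidine, CH2Cl2, −78 °C; then Me3SiC≡CCH2Li (from 6, nBuLi, THF, −78 °C), −78 → −40 °C
Reagents that add atoms: triflic anhydride, O=S(=O)(OS(=O)(=O)C(F)(F)F)C(F)(F)F (gives the triflate group of 7 only)
Why: SN2 alkylation of a propargyllithium by a primary triflate forms C4–C5; at −78 °C the triflate carbon reacts far faster than the trisubstituted epoxide, so both stereocentres are untouched.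

Step 5
Reactants: 8 (2R,3R)-2-methyl-2-(4-methylpent-3-en-1-yl)-3-[4-(trimethylsilyl)but-3-yn-1-yl]oxirane
Product: 10 (2E)-2-methyl-5-{(2R,3R)-2-methyl-3-[4-(trimethylsilyl)but-3-yn-1-yl]oxiran-2-yl}pent-2-enal, via allylic alcohol 9 (not isolated)
Conditions: SeO2 (cat.), tBuOOH, CH2Cl2, 0 °C → rt; then MnO2, CH2Cl2, rt
Reagents that add atoms: tert-butyl hydroperoxide, CC(C)(C)OO (oxygen source for the SeO2 cycle)
Why: Selenium dioxide allylic oxidation (ene reaction then [2,3]-shift) selects the (E)-methyl group of the terminal trisubstituted alkene, and MnO2 converges alcohol and over-oxidised material to the (E)-enal.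

Step 6
Reactants: 10 (2E)-2-methyl-5-{(2R,3R)-2-methyl-3-[4-(trimethylsilyl)but-3-yn-1-yl]oxiran-2-yl}pent-2-enal
Product: 11 (2R,3R)-2-methyl-2-[(3E)-4-methylhexa-3,5-dien-1-yl]-3-[4-(trimethylsilyl)but-3-yn-1-yl]oxirane
Conditions: Ph3PCH3Br, NaN(SiMe3)2, THF, 0 °C; then 10, −78 °C → rt
Reagents that add atoms: methyltriphenylphosphonium bromide, C[P+](c1ccccc1)(c1ccccc1)c1ccccc1.[Br-]
Why: Wittig methylenation of the enal gives the C10–C13 diene without touching the epoxide or the silylalkyne.

Step 7
Reactants: 11 (2R,3R)-2-methyl-2-[(3E)-4-methylhexa-3,5-dien-1-yl]-3-[4-(trimethylsilyl)but-3-yn-1-yl]oxirane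
Product: 12 (2R,3R)-3-(but-3-yn-1-yl)-2-methyl-2-[(3E)-4-methylhexa-3,5-dien-1-yl]oxirane
Conditions: K2CO3, MeOH, rt
Reagents that add atoms: none
Why: Base-catalysed protodesilylation of the alkynylsilane frees the terminal alkyne needed for carbometalation.

Step 8
Reactants: 12 (2R,3R)-3-(but-3-yn-1-yl)-2-methyl-2-[(3E)-4-methylhexa-3,5-dien-1-yl]oxirane; 3 methyl 3-(bromomethyl)-4-(triisopropylsilyloxy)benzoate
Product: 14 methyl 3-[(2Z,6R,7R,10E)-6,7-epoxy-7,11-dimethyl-3-(trimethylsilylmethyl)trideca-2,10,12-trienyl]-4-(triisopropylsilyloxy)benzoate, via alkenylcopper 13 (not isolated)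
Conditions: Me3SiCH2MgCl, CuBr·SMe2, Et2O/Me2S, −45 °C; 12, −45 → −15 °C; then 3, THF/DMPU, −30 → 0 °C
Reagents that add atoms: (trimethylsilyl)methylmagnesium chloride, C[Si](C)(C)C[Mg]Cl; CuBr·SMe2, CSC.[Cu]Br (copper of 13 only)
Why: Normant syn-carbocupration puts CH2SiMe3 on C3 and copper on C2 cis to each other, and alkylation of the alkenylcopper by the benzylic bromide goes with retention, so C1 ends cis to CH2SiMe3 (2Z), the geometry the chair cyclisation needs; organocopper reagents should leave the trisubstituted epoxide, the diene and the ester alone at these temperatures.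

Step 9
Reactants: 14 methyl 3-[(2Z,6R,7R,10E)-6,7-epoxy-7,11-dimethyl-3-(trimethylsilylmethyl)trideca-2,10,12-trienyl]-4-(triisopropylsilyloxy)benzoate
Product: 15 methyl 3-[(2Z,6S,7R,10E)-6-bromo-7-hydroxy-7,11-dimethyl-3-(trimethylsilylmethyl)trideca-2,10,12-trienyl]-4-(triisopropylsilyloxy)benzoate
Conditions: Li2NiBr4 (0.4 M in THF), THF, 0 °C → rt
Reagents that add atoms: dilithium tetrabromonickelate, [Li+].[Li+].[Ni+2].[Br-].[Br-].[Br-].[Br-]
Why: SN2 epoxide opening by soft bromide at the secondary carbon C6 with inversion should give the anti bromohydrin (6S-bromide, 7R-tertiary alcohol).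

Step 10
Reactants: 15 methyl 3-[(2Z,6S,7R,10E)-6-bromo-7-hydroxy-7,11-dimethyl-3-(trimethylsilylmethyl)trideca-2,10,12-trienyl]-4-(triisopropylsilyloxy)benzoate
Product: 16 methyl 3-[(2Z,6S,7R,10E)-6-bromo-7-chloro-7,11-dimethyl-3-(trimethylsilylmethyl)trideca-2,10,12-trienyl]-4-(triisopropylsilyloxy)benzoate
Conditions: 1-chloro-N,N,2-trimethylprop-1-en-1-amine, CH2Cl2, 0 °C
Reagents that add atoms: 1-chloro-N,N,2-trimethylprop-1-en-1-amine, CC(C)=C(Cl)N(C)C
Why: Neutral deoxychlorination of the tertiary alcohol with an α-chloroenamine; departure of the activated oxygen is assisted by the anti bromine, so chloride should return at C7 with retention and give the anti bromochloride without acid that would harm the allylsilane.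

Step 11
Reactants: 16 methyl 3-[(2Z,6S,7R,10E)-6-bromo-7-chloro-7,11-dimethyl-3-(trimethylsilylmethyl)trideca-2,10,12-trienyl]-4-(triisopropylsilyloxy)benzoate
Product: 17 methyl 3-{[(2R,6S,7S)-6-bromo-7-methyl-3-methylidene-7-((3E)-4-methylhexa-3,5-dienyl)cyclohexyl]methyl}-4-(triisopropylsilyloxy)benzoate (ring atoms C2 to C7 as in the plan)
Conditions: (CF3)2CHOH, 2,6-di-tert-butyl-4-methylpyridine, 0 °C → rt, 2 mM
Reagents that add atoms: none
Why: Solvolysis of the tertiary chloride with bromine participation gives a configurationally defined bromonium ion, which the C2=C3 allylsilane captures at C7 through a chair transition state (Br, C8 and C1 equatorial), so C6 keeps its configuration, C7 is formed with net retention, C2 follows from the chair, and loss of silicon fixes the alkene as the exocyclic methylene (bromonium-initiated cation–olefin cyclisation with allylsilane termination).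

Step 12
Reactants: 17 methyl 3-{[(2R,6S,7S)-6-bromo-7-methyl-3-methylidene-7-((3E)-4-methylhexa-3,5-dienyl)cyclohexyl]methyl}-4-(triisopropylsilyloxy)benzoate
Product: 18 3-{[(2R,6S,7S)-6-bromo-7-methyl-3-methylidene-7-((3E)-4-methylhexa-3,5-dienyl)cyclohexyl]methyl}-4-(triisopropylsilyloxy)benzoic acid
Conditions: Me3SnOH, ClCH2CH2Cl, 80 °C; 5% aq HCl work-up
Reagents that add atoms: trimethyltin hydroxide, C[Sn](C)(C)O
Why: Near-neutral methyl ester cleavage with Me3SnOH should spare the aryl silyl ether, the secondary bromide and the diene.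

Step 13
Reactants: 19 (2E)-3-ethoxy-2-methylprop-2-enal
Product: 20 sodium (1E)-2-methyl-3-oxoprop-1-en-1-olate
Conditions: NaOH (1.0 equiv), H2O, rt; evaporate, dry in vacuo
Reagents that add atoms: sodium hydroxide, [Na+].[OH-]
Why: Addition–elimination of hydroxide on the vinylogous ester gives the symmetrical 2-methylmalonaldehyde enolate.

Step 14
Reactants: 18 the benzoic acid of step 12; 20 sodium (1E)-2-methyl-3-oxoprop-1-en-1-olate
Product: 22 (1E)-2-methyl-3-oxoprop-1-enyl ester of acid 18, via acid chloride 21 (not isolated)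
Conditions: 18, 1-chloro-N,N,2-trimethylprop-1-en-1-amine, CH2Cl2, 0 °C → rt; then 20, MeCN, 0 °C
Reagents that add atoms: 1-chloro-N,N,2-trimethylprop-1-en-1-amine, CC(C)=C(Cl)N(C)C (chlorine of 21 only)
Why: O-Acylation of the malonaldehyde enolate by an acid chloride made under neutral conditions; the β-acyloxy enal should form as the (E) isomer (acyloxy trans to formyl), the preferred geometry of such push–pull alkenes.

Step 15
Reactants: 22 (1E)-2-methyl-3-oxoprop-1-enyl ester of acid 18
Product: 23 (1E)-3-hydroxy-2-methylprop-1-enyl ester of acid 18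
Conditions: NaBH4, CeCl3·7H2O, MeOH/THF, −78 °C
Reagents that add atoms: none
Why: Luche 1,2-reduction of the enal; in the (E) isomer the new CH2OH is trans to the acyloxy group, so acyl migration cannot occur.

Step 16
Reactants: 23 (1E)-3-hydroxy-2-methylprop-1-enyl ester of acid 18
Product: 24 (1E)-3-chloro-2-methylprop-1-enyl ester of acid 18
Conditions: 1-chloro-N,N,2-trimethylprop-1-en-1-amine, CH2Cl2, 0 °C
Reagents that add atoms: 1-chloro-N,N,2-trimethylprop-1-en-1-amine, CC(C)=C(Cl)N(C)C
Why: Neutral deoxychlorination of the primary allylic alcohol (SN2 on the alkoxy-iminium ion, no excess chloride) should keep the (E) enol ester geometry.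

Step 17
Reactants: 24 (1E)-3-chloro-2-methylprop-1-enyl ester of acid 18
Product: 26 O-triisopropylsilyl (2R,6S,7S,10E,14S)-10,11-didehydro macrolide (15-membered lactone with C10=C11 and the C14 isopropenyl group), via alkylzirconocene 25 (not isolated)
Conditions: Cp2Zr(H)Cl (1.2 equiv), CH2Cl2, rt, 30 min; then slow addition (10 h) to CuCl (20 mol %), AgNTf2 (20 mol %), chiral BINOL-derived phosphoramidite ligand (22 mol %), CH2Cl2, 0 °C → rt, final 1 mM
Reagents that add atoms: Cp2Zr(H)Cl, [H][Zr](Cl)(C1C=CC=C1)C1C=CC=C1 (zirconium of 25 only; 26 keeps only its hydrogen)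
Why: Proposed new method: Hydrozirconation of the terminal vinyl group of the diene gives the primary C13 alkylzirconocene, which transmetalates to the chiral phosphoramidite–copper complex; the alkylcopper adds anti SN2′ to the enol-ester carbon C14 of the 3-acyloxyallyl chloride, and the resulting allyl species of trivalent copper reductively eliminates, forming C13–C14 and moving the double bond into the isopropenyl group. The closest known reactions are the copper-catalysed asymmetric allylic alkylation of 3-bromopropenyl esters with alkyl Grignard reagents, which gives α-branched allylic esters, and copper-catalysed allylic alkylations with alkylzirconocenes from hydrozirconation; their intramolecular, macrocyclising combination has not been shown. The 15-membered lactone closes in the exo mode of an SN2′ substitution (15-exo), the ester oxygen being already in the ring and the new alkene falling outside it. The new stereocentre C14 is set by the chiral ligand on copper, which selects the face of the (E)-enol ester anti to the leaving chloride; the ligand enantiomer is chosen for 14S and the remote ring stereocentres should not interfere. The step needs γ- over α-attack (favoured by the acyloxy substituent and the phosphoramidite–copper catalyst), hydrozirconation of the vinyl group only (secured by the steric sensitivity of Cp2Zr(H)Cl towards 1,1-disubstituted and trisubstituted alkenes) and ring closure over oligomerisation (secured by slow addition at about 1 mM). The secondary bromide, the aryl silyl ether and both ester groups should be inert to the zirconium hydride over the short contact time and to the copper catalyst.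

Step 18
Reactants: 26 O-triisopropylsilyl (2R,6S,7S,10E,14S)-10,11-didehydro macrolide
Product: 27 O-triisopropylsilyl (2R,6S,7S,10S,11S,14S)-10,11-epoxy macrolide
Conditions: L-fructose-derived Shi ketone (ent-Shi ketone, 30 mol %), KHSO5, K2CO3, Bu4NHSO4, MeCN/CH2(OMe)2/aq Na2B4O7 buffer, 0 °C
Reagents that add atoms: potassium peroxymonosulfate, [K+].[O-]S(=O)(=O)OO
Why: Shi asymmetric epoxidation; the chiral dioxirane should react fastest with the only trisubstituted, non-deactivated alkene C10=C11 (the exocyclic methylene and the ester-bearing isopropenyl group are 1,1-disubstituted), and by the spiro transition-state model the L-fructose-derived ketone should give the (10S,11S)-epoxide.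

Step 19
Reactants: 27 O-triisopropylsilyl (2R,6S,7S,10S,11S,14S)-10,11-epoxy macrolide
Product: 28 O-triisopropylsilyl bromophycolide E
Conditions: Li2NiBr4 (0.4 M in THF), THF, 0 °C → rt
Reagents that add atoms: dilithium tetrabromonickelate, [Li+].[Li+].[Ni+2].[Br-].[Br-].[Br-].[Br-]
Why: SN2 epoxide opening by soft bromide at the secondary carbon C10 with inversion should give the (10R)-bromide and leave the (11S)-tertiary alcohol, the anti bromohydrin of the target.

Step 20
Reactants: 28 O-triisopropylsilyl bromophycolide E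
Product: 29 bromophycolide E
Conditions: Bu4NF, AcOH (1:1), THF, 0 °C
Reagents that add atoms: none
Why: Fluoride desilylation of the aryl silyl ether; buffering with acetic acid keeps the medium non-basic, so the bromohydrin should not close to the epoxide and the lactone should stay intact.

**Compound list**
1 | methyl 4-hydroxy-3-methylbenzoate | COC(=O)c1ccc(O)c(C)c1 | starting material
2 | methyl 3-methyl-4-(triisopropylsilyloxy)benzoate | COC(=O)c1ccc(O[Si](C(C)C)(C(C)C)C(C)C)c(C)c1 | intermediate
3 | methyl 3-(bromomethyl)-4-(triisopropylsilyloxy)benzoate | COC(=O)c1ccc(O[Si](C(C)C)(C(C)C)C(C)C)c(CBr)c1 | intermediate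
4 | geraniol, (2E)-3,7-dimethylocta-2,6-dien-1-ol | CC(C)=CCC/C(C)=C/CO | starting material
5 | (2R,3R)-2,3-epoxygeraniol, [(2R,3R)-3-methyl-3-(4-methylpent-3-en-1-yl)oxiran-2-yl]methanol | OC[C@H]1O[C@]1(C)CCC=C(C)C | intermediate
6 | 1-(trimethylsilyl)propyne | CC#C[Si](C)(C)C | starting material
7 | [(2R,3R)-3-methyl-3-(4-methylpent-3-en-1-yl)oxiran-2-yl]methyl trifluoromethanesulfonate | O=S(=O)(OC[C@H]1O[C@]1(C)CCC=C(C)C)C(F)(F)F | intermediate (not isolated)
8 | (2R,3R)-2-methyl-2-(4-methylpent-3-en-1-yl)-3-[4-(trimethylsilyl)but-3-yn-1-yl]oxirane | C[Si](C)(C)C#CCC[C@H]1O[C@]1(C)CCC=C(C)C | intermediate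
9 | (2E)-2-methyl-5-{(2R,3R)-2-methyl-3-[4-(trimethylsilyl)but-3-yn-1-yl]oxiran-2-yl}pent-2-en-1-ol | C[Si](C)(C)C#CCC[C@H]1O[C@]1(C)CC/C=C(C)/CO | intermediate (not isolated)
10 | (2E)-2-methyl-5-{(2R,3R)-2-methyl-3-[4-(trimethylsilyl)but-3-yn-1-yl]oxiran-2-yl}pent-2-enal | C[Si](C)(C)C#CCC[C@H]1O[C@]1(C)CC/C=C(C)/C=O | intermediate
11 | (2R,3R)-2-methyl-2-[(3E)-4-methylhexa-3,5-dien-1-yl]-3-[4-(trimethylsilyl)but-3-yn-1-yl]oxirane | C[Si](C)(C)C#CCC[C@H]1O[C@]1(C)CC/C=C(C)/C=C | intermediate
12 | (2R,3R)-3-(but-3-yn-1-yl)-2-methyl-2-[(3E)-4-methylhexa-3,5-dien-1-yl]oxirane | C#CCC[C@H]1O[C@]1(C)CC/C=C(C)/C=C | intermediate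
13 | alkenylcopper from syn-addition of Me3SiCH2Cu to 12 (Cu on C2 cis to CH2SiMe3; as its MgBrCl complex) | [Cu]/C=C(\C[Si](C)(C)C)CC[C@H]1O[C@]1(C)CC/C=C(C)/C=C | intermediate (not isolated)
14 | methyl 3-[(2Z,6R,7R,10E)-6,7-epoxy-7,11-dimethyl-3-(trimethylsilylmethyl)trideca-2,10,12-trienyl]-4-(triisopropylsilyloxy)benzoate | COC(=O)c1ccc(O[Si](C(C)C)(C(C)C)C(C)C)c(C/C=C(\C[Si](C)(C)C)CC[C@H]2O[C@]2(C)CC/C=C(C)/C=C)c1 | intermediate
15 | methyl 3-[(2Z,6S,7R,10E)-6-bromo-7-hydroxy-7,11-dimethyl-3-(trimethylsilylmethyl)trideca-2,10,12-trienyl]-4-(triisopropylsilyloxy)benzoate | COC(=O)c1ccc(O[Si](C(C)C)(C(C)C)C(C)C)c(C/C=C(\C[Si](C)(C)C)CC[C@H](Br)[C@@](O)(C)CC/C=C(C)/C=C)c1 | intermediate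
16 | methyl 3-[(2Z,6S,7R,10E)-6-bromo-7-chloro-7,11-dimethyl-3-(trimethylsilylmethyl)trideca-2,10,12-trienyl]-4-(triisopropylsilyloxy)benzoate | COC(=O)c1ccc(O[Si](C(C)C)(C(C)C)C(C)C)c(C/C=C(\C[Si](C)(C)C)CC[C@H](Br)[C@@](Cl)(C)CC/C=C(C)/C=C)c1 | intermediate
17 | methyl 3-{[(2R,6S,7S)-6-bromo-7-methyl-3-methylidene-7-((3E)-4-methylhexa-3,5-dienyl)cyclohexyl]methyl}-4-(triisopropylsilyloxy)benzoate (ring C2–C7 as in the plan; Br, C7-methyl and ArCH2 all cis) | C=C/C(C)=C/CC[C@@]1(C)[C@H](Cc2cc(ccc2O[Si](C(C)C)(C(C)C)C(C)C)C(=O)OC)C(=C)CC[C@@H]1Br | intermediate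
18 | benzoic acid corresponding to 17 | C=C/C(C)=C/CC[C@@]1(C)[C@H](Cc2cc(ccc2O[Si](C(C)C)(C(C)C)C(C)C)C(=O)O)C(=C)CC[C@@H]1Br | intermediate
19 | (2E)-3-ethoxy-2-methylprop-2-enal (3-ethoxy-2-methylacrolein) | CCO/C=C(\C)C=O | starting material
20 | sodium (1E)-2-methyl-3-oxoprop-1-en-1-olate (sodium 2-methylmalonaldehyde enolate) | [Na+].[O-]/C=C(\C)C=O | intermediate
21 | benzoyl chloride corresponding to 18 | C=C/C(C)=C/CC[C@@]1(C)[C@H](Cc2cc(ccc2O[Si](C(C)C)(C(C)C)C(C)C)C(=O)Cl)C(=C)CC[C@@H]1Br | intermediate (not isolated)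
22 | (1E)-2-methyl-3-oxoprop-1-enyl ester of acid 18 | C=C/C(C)=C/CC[C@@]1(C)[C@H](Cc2cc(ccc2O[Si](C(C)C)(C(C)C)C(C)C)C(=O)O/C=C(\C)C=O)C(=C)CC[C@@H]1Br | intermediate
23 | (1E)-3-hydroxy-2-methylprop-1-enyl ester of acid 18 | C=C/C(C)=C/CC[C@@]1(C)[C@H](Cc2cc(ccc2O[Si](C(C)C)(C(C)C)C(C)C)C(=O)O/C=C(\C)CO)C(=C)CC[C@@H]1Br | intermediate
24 | (1E)-3-chloro-2-methylprop-1-enyl ester of acid 18 | C=C/C(C)=C/CC[C@@]1(C)[C@H](Cc2cc(ccc2O[Si](C(C)C)(C(C)C)C(C)C)C(=O)O/C=C(\C)CCl)C(=C)CC[C@@H]1Br | intermediate
25 | C13 chlorobis(cyclopentadienyl)zirconium alkyl from hydrozirconation of the vinyl group of 24 | Cl[Zr](C1C=CC=C1)(C2C=CC=C2)CC/C(C)=C/CC[C@@]3(C)[C@H](Cc4cc(ccc4O[Si](C(C)C)(C(C)C)C(C)C)C(=O)O/C=C(\C)CCl)C(=C)CC[C@@H]3Br | intermediate (not isolated)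
26 | O-triisopropylsilyl (2R,6S,7S,10E,14S)-10,11-didehydro macrolide (15-membered lactone; C10=C11; isopropenyl on C14) | C=C(C)[C@@H]1CC/C(C)=C/CC[C@@]2(C)[C@H](Cc3cc(ccc3O[Si](C(C)C)(C(C)C)C(C)C)C(=O)O1)C(=C)CC[C@@H]2Br | intermediate
27 | O-triisopropylsilyl (2R,6S,7S,10S,11S,14S)-10,11-epoxy macrolide | C=C(C)[C@@H]1CC[C@]3(C)O[C@H]3CC[C@@]2(C)[C@H](Cc4cc(ccc4O[Si](C(C)C)(C(C)C)C(C)C)C(=O)O1)C(=C)CC[C@@H]2Br | intermediate
28 | O-triisopropylsilyl bromophycolide E (2R,6S,7S,10R,11S,14S) | C=C(C)[C@@H]1CC[C@](C)(O)[C@H](Br)CC[C@@]2(C)[C@H](Cc3cc(ccc3O[Si](C(C)C)(C(C)C)C(C)C)C(=O)O1)C(=C)CC[C@@H]2Br | intermediate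
29 | bromophycolide E (2R,6S,7S,10R,11S,14S) | C=C(C)[C@@H]1CC[C@](C)(O)[C@H](Br)CC[C@@]2(C)[C@H](Cc3cc(ccc3O)C(=O)O1)C(=C)CC[C@@H]2Br | target

**Step count and risks**
Total step count: 20. Longest linear sequence: 17 steps (geraniol 4 to 29 through steps 3–12 and 14–20).

Steps most likely to fail:

1. Step 17 (proposed new method). The alkylcopper may react between molecules faster than within one (oligomerisation). The catalyst may control the face of the enol ester poorly in a macrocyclic transition state. Substitution may occur at the chloride-bearing carbon, or the zirconium hydride may not fully discriminate the vinyl group from the other alkenes. Fallback with known chemistry, closing the ring by lactonisation instead: set out from 17. Hydrozirconation of the vinyl group with Cp2Zr(H)Cl followed by iodine gives the primary C13 iodide F1. Iodine–zinc exchange with Et2Zn (cat. CuI) gives the alkyl(ethyl)zinc F2 (not isolated). It adds to methacrolein under Ti(OiPr)4/(1R,2R)-1,2-bis(trifluoromethanesulfonamido)cyclohexane catalysis (catalytic asymmetric organozinc addition) to give the (14S)-allylic alcohol F3. Me3SnOH then cleaves the methyl ester to the seco acid F4. Yamaguchi macrolactonisation (2,4,6-trichlorobenzoyl chloride, Et3N, then DMAP, toluene, high dilution) gives 26, where the route continues with step 18.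

2. Step 11. The allylsilane may be protodesilylated by acid released in the fluorinated alcohol. The bromonium ion may be captured by solvent or by the diene. Bromonium transfer between alkenes may erode the enantiomeric purity. Fallback that starts the cyclisation from oxygen and installs bromine afterwards: set out from 14. Acid-catalysed hydration (cat. HClO4, THF/H2O, 0 °C) opens the epoxide at the tertiary carbon with inversion to the (6R,7S)-diol F5. Mesylation of the secondary hydroxyl gives the mesylate F6 (not isolated), which closes with K2CO3/MeOH, with inversion at C6, to the enantiomeric (6S,7S)-epoxide F7. Me2AlCl in CH2Cl2 at −78 °C triggers an epoxide-initiated, allylsilane-terminated cyclisation (C2 attacks C7 anti to oxygen through the chair) to the equatorial (6S)-alcohol F8, which has the ring stereocentres of 17. Dess–Martin oxidation gives the ketone F9. LiBH(sBu)3 at −78 °C reduces it from the equatorial side to the axial (6R)-alcohol F10. Appel bromination (CBr4, PPh3) with inversion gives 17; this last displacement at a neopentyl-type carbon is the weak point of the fallback.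

3. Step 8. The α-silyl organocopper may add too slowly to the alkyne, and the magnesium halide may open the epoxide over the long reaction time. Fallback using boron in place of stoichiometric copper–magnesium: set out from 12. Copper-catalysed borylcupration–alkylation (CuCl, Xantphos, NaOtBu, B2pin2, Me3SiCH2I, THF) gives the (Z)-alkenyl boronate F11, with boron on C2 cis to CH2SiMe3. Suzuki–Miyaura coupling with the benzylic bromide 3 (PdCl2(dppf), K3PO4, THF/H2O) gives 14.

**Further compounds**
F1 | step 17 | C13 primary iodide from hydrozirconation–iodination of 17 | ICC/C(C)=C/CC[C@@]1(C)[C@H](Cc2cc(ccc2O[Si](C(C)C)(C(C)C)C(C)C)C(=O)OC)C(=C)CC[C@@H]1Br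
F2 | step 17 | C13 alkyl(ethyl)zinc from F1 (not isolated) | CC[Zn]CC/C(C)=C/CC[C@@]1(C)[C@H](Cc2cc(ccc2O[Si](C(C)C)(C(C)C)C(C)C)C(=O)OC)C(=C)CC[C@@H]1Br
F3 | step 17 | (14S)-allylic alcohol, seco methyl ester | C=C(C)[C@@H](O)CC/C(C)=C/CC[C@@]1(C)[C@H](Cc2cc(ccc2O[Si](C(C)C)(C(C)C)C(C)C)C(=O)OC)C(=C)CC[C@@H]1Br
F4 | step 17 | (14S)-seco acid | C=C(C)[C@@H](O)CC/C(C)=C/CC[C@@]1(C)[C@H](Cc2cc(ccc2O[Si](C(C)C)(C(C)C)C(C)C)C(=O)O)C(=C)CC[C@@H]1Br
F5 | step 11 | (6R,7S)-6,7-diol from 14 | COC(=O)c1ccc(O[Si](C(C)C)(C(C)C)C(C)C)c(C/C=C(\C[Si](C)(C)C)CC[C@@H](O)[C@@](C)(O)CC/C=C(C)/C=C)c1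
F6 | step 11 | (6R,7S)-6-mesylate of F5 (not isolated) | COC(=O)c1ccc(O[Si](C(C)C)(C(C)C)C(C)C)c(C/C=C(\C[Si](C)(C)C)CC[C@@H](OS(C)(=O)=O)[C@@](C)(O)CC/C=C(C)/C=C)c1
F7 | step 11 | (6S,7S)-epoxide, enantiomeric at the oxirane to 14 | COC(=O)c1ccc(O[Si](C(C)C)(C(C)C)C(C)C)c(C/C=C(\C[Si](C)(C)C)CC[C@@H]2O[C@@]2(C)CC/C=C(C)/C=C)c1
F8 | step 11 | (2R,6S,7S)-6-hydroxy analogue of 17 (equatorial alcohol) | C=C/C(C)=C/CC[C@@]1(C)[C@H](Cc2cc(ccc2O[Si](C(C)C)(C(C)C)C(C)C)C(=O)OC)C(=C)CC[C@@H]1O
F9 | step 11 | (2R,7S)-6-ketone | C=C/C(C)=C/CC[C@@]1(C)[C@H](Cc2cc(ccc2O[Si](C(C)C)(C(C)C)C(C)C)C(=O)OC)C(=C)CCC1=O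
F10 | step 11 | (2R,6R,7S)-6-hydroxy analogue of 17 (axial alcohol) | C=C/C(C)=C/CC[C@@]1(C)[C@H](Cc2cc(ccc2O[Si](C(C)C)(C(C)C)C(C)C)C(=O)OC)C(=C)CC[C@H]1O
F11 | step 8 | (Z)-alkenyl pinacol boronate from 12 (B on C2 cis to CH2SiMe3) | CC1(C)OB(/C=C(\C[Si](C)(C)C)CC[C@H]2O[C@]2(C)CC/C=C(C)/C=C)OC1(C)C
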